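The constants used here were chosen freely; no experiment stands behind them.

Larch is the neighbour of maple: the same Q, but a third of its G.

| flask | Q | G | time |
|---|---|---|---|
| maple | 0.80 M | 0.480 M | 25 min |
| larch | 0.80 M | 0.160 M | 25 min |

    Q + G → Q.G (k1 = 0.412 /M/min)
    J → X (k2 = 0.00237 /min)
    2 Q → Q2 (k3 = 0.659 /M/min)
    Q ⇌ J (K4 = 1.7, k4 = 0.295 /min)

* which of these there is most of at the end, counted by the Q in it, maple (X / Q / J / Q2)
* which of these there is most of at the end, counted by the Q in it, larch (X / Q / J / Q2)
* how much there is at the end of the one of these that leads, in percent of the Q charged: maple
* how much there is at the end of the one of these that leads, in percent of the Q charged: larch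

- percent here means Q units held: one Q2 counts as two
- a doubled species enters its step squared and goes two at a time
- run time (maple): 25 min

Not every constant has to be known well. J goes to X with a half-life of 4.9 h, against a run of 25 min, so a poor value moves the ending little. The speed of the exchange has to be known well. J is not charged, and Q and J relax by that step alone in 1.48 min, while the first half-life of Q by dimerisation at its charge is 0.948 min, so Q2 starts forming before the shelter stands. The position of the exchange has to be known too: once relaxed, J shelters Q, which stands at 37.0% of the pool of Q and J. G is the limiting reagent by charge, and each Q.G takes one G, so the G balance caps Q.G at 20.0% of the Q charged in larch and 60.0% in maple. Within those caps, the two drains compete for Q.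

At the start of larch, Q goes 16 to Q2 for each one to Q.G. Kept as 5.92 for larch and 1.97 for maple, the sheltered split is the Q going to Q2 for each Q going to Q.G, with Q at its share of the charge and G at its charge. The share of spent Q that reaches Q2 is then 85.6% in larch and 66.4% in maple. An error of 10% in the split moves these shares by about 1.23% and 2.23%. With dimerisation as its single drain and Q at that share from the first moment, the pool falls to 21.7% of the charge by the end, a figure on the high side, since the shelter in fact forms late. This reckoning therefore gives Q2 the lead, at 67.0% in larch and 52.0% in maple.

The forecast names Q2 for maple at 55% and Q2 for larch at 68%, a little above this reckoning , and says “Less G in larch means less Q lost to Q.G”.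

The simulation gives Q2 at 57.4% in maple and Q2 at 70.6% in larch. The reckoning parts from it on the pool: larch keeps 16.2% of Q and J, not 21.7%. Q2 over Q.G reads 5.81 in larch against a split of 5.92, and 1.83 in maple against 1.97. Maple trails larch because of its higher G: given larch's G, maple reads 70.6% of Q2 instead of 57.4%, a gain of 13 percentage points.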